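Assumption: the target is drawn without a descriptor for the C4–N1' axis, so the axis is treated as configurationally undefined and all N-aryl indoles of the route are handled as racemic or freely rotating material.

## The problem

Rivularin B is a 4,1'-biindole. C4 of a 7-methoxy-1H-indole (indole A, unprimed atoms) is bonded to N1' of a second indole (indole B, primed atoms), and bromine sits on C3, C5, C3' and C5'. The C4–N1' bond lies between C5–Br and the peri position C3, so forming it by cross-coupling on a finished indole A would mean coupling at a carbon hindered on both sides while other aryl bromides are present. The bromines are of two kinds. C3 and C3' are the innately nucleophilic pyrrole positions and can be brominated at the very end. C5 and C5' cannot be reached selectively on the biindole, so they must arrive with the building blocks and survive all later steps, which excludes catalytic hydrogenation and late use of zerovalent palladium. There is no stereocentre, and the hindered C4–N1' axis is the only stereochemical element. The N–H 3-bromoindole is sensitive to acid and oxidants and should be the last function made. The enabling feature lies in indole A: N1 on C7a and C3 on C3a are ortho neighbours, and C7a also adjoins the methoxy carbon C7. This is the methyl/nitro/methoxy 1,2,3-pattern of commercial 3-methyl-2-nitroanisole 1, whose methyl group (the future C3) is acidified by the nitro group (the future N1).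

## Retrosynthesis

**14 to 13.** The C3–Br and C3'–Br bonds are cut first. Both carbons are indole β-positions, the most nucleophilic sites of the molecule, so one electrophilic bromination should serve both. The precursor 13 carries only the two bromines that cannot be introduced late. The forward reaction must stop after two brominations and must not touch C2 or C6.

**13 to 11.** The N1–C2 bond of indole A is cut, which leads back to the ortho-nitro enamine 11. Cutting N1–C7a instead (nitrene insertion) would leave a C2 ester to be removed. Cutting C3–C3a by a vinyl-organometallic addition to a nitroarene would bring a Grignard reagent onto a brominated nitroarene. The chosen cut needs only reduction: the amine of aminoenamine 12 closes onto the enamine carbon and the secondary amine leaves. The forward reaction must reduce the nitro group without cleaving C–Br, and it gives N1–H directly, so no protecting group is needed.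

**11 to 10.** The C2–C3 double bond of the enamine is cut, leaving the ortho-nitrotoluene 10. Forward, the nitro-acidified methyl group condenses with a formamide acetal in the presence of a cyclic secondary amine. The methyl group of 10 is flanked by the nitro group and by indole B, so the condensation must tolerate a crowded benzylic position.

**10 to 5 and 8.** N1'–C2' and N1'–C7a' are cut rather than the aryl–nitrogen bond C4–N1'. Indole B is thus grown on a nitrogen that is already attached to the future C4, and no coupling at a di-ortho-substituted carbon is required. The precursors are aniline 5 and arylacetaldehyde 8, two small benzene derivatives. Forward, condensation gives aldimine 9 and a copper-catalysed closure joins its nitrogen to the iodide-bearing carbon. The reaction must select C–I over the two C–Br bonds.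

**8 to 6.** The C2'–C3' bond is cut: 8 is the one-carbon homologue of commercial 5-bromo-2-iodobenzaldehyde 6, reached through enol ether 7 by methoxymethylenation and hydrolysis. The bromine of 6 is already at the position that becomes C5'.

**5 to 4.** The C–Br bond ortho to the amine (the future C5–Br) is cut. In aniline 4 the amino group has its para position occupied by methoxy and one ortho position by methyl, so its directing effect points at a single carbon.

**4 to 2 to 1.** The C–N bond of 4 (the future C4–N1') is cut to aryl bromide 2, which is aminated through imine 3 with an ammonia surrogate. Compound 2 in turn comes from 1 by bromination para to methoxy. Nitrating a nitro-free precursor of 4 was weighed and dropped: with the amine protonated, the open position para to the methyl group is expected to win over the one wedged between methyl and methoxy. The methyl/nitro/methoxy triad is therefore bought in with 1, and the nitrogen is added at the only position that the methoxy group activates strongly.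

## Roads not taken

**Alternative 1:** Fischer indolization for indole B. The cut is C3'–C3a' together with N1'–C2'. Forward, the pyruvate-derived hydrazone ethyl (E)-2-{2-(4-bromophenyl)-2-(5-bromo-7-methoxy-1-tosylindol-4-yl)hydrazinylidene}propanoate A2 would tautomerize under acid, undergo the [3,3] shift onto the 4-bromophenyl ring and close to ethyl 5-bromo-1-(5-bromo-7-methoxy-1-tosylindol-4-yl)indole-2-carboxylate A1.
- Merits: the Fischer reaction is dependable; the regiochemistry is fixed because both ortho positions of the indole A ring are blocked; and the C5' bromine comes from a simple para-bromophenyl unit, with no sensitive arylacetaldehyde.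
- Weak points: the 1,1-diarylhydrazine behind A2 needs a diarylamine made by coupling at the hindered C4, followed by N-amination. A1 then still carries an ester and a tosyl group, so hydrolysis, a hot decarboxylation in the presence of aryl bromides, and detosylation follow.
- Comparison: its ring-forming step is probably more robust than step 5 of the chosen plan. Against this, the chosen plan avoids any coupling at a crowded carbon, uses no protecting group and needs no decarboxylation.

**Alternative 2:** Hemetsberger closure of indole A. The cut is N1–C7a. Forward, thermolysis of methyl (Z)-2-azido-3-[3-bromo-2-(5-bromoindol-1-yl)-5-methoxyphenyl]acrylate A4 would generate a vinyl nitrene that inserts into the only free ortho C–H, giving methyl 5-bromo-4-(5-bromoindol-1-yl)-7-methoxy-1H-indole-2-carboxylate A3.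
- Merits: the aldehyde behind A4 could carry indole B from the start, attached by nucleophilic aromatic substitution of an ortho fluoride, so A3 is reached in fewer steps than 13. In step count to the biindole skeleton this road is the shorter one.
- Weak points: the condensation with an azidoacetate at an aldehyde flanked by indole B is often low-yielding; the azide must be heated; and A3 needs saponification and copper-mediated decarboxylation near 200 °C, where aryl bromides are at risk.
- Comparison: the chosen plan is longer up to 13, but 13 is formed at about 90 °C with no carboxyl group to remove and no azide to handle.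

**Alternative 3:** indole B grown on a preformed indole A. The cut is N1'–C2' and N1'–C7a', the same as in step 5 of the chosen plan. Forward, 4-amino-5-bromo-7-methoxy-1-tosylindole A6 would condense with aldehyde 8 and close under copper catalysis to 5-bromo-4-(5-bromoindol-1-yl)-7-methoxy-1-tosylindole A5.
- Merits: the last ring is formed convergently, and indole A would be made on a nitrotoluene whose methyl group is not yet crowded by indole B. That is a real advantage over step 6 of the chosen plan.
- Weak points: A6 needs N-protection and later deprotection, and brominating ortho to its amine competes with bromination at C3 of the same indole.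
- Comparison: both roads rely on the same copper closure, so neither gains there. The chosen plan brominates a simple aniline in which the amine is the only strong director, and it uses no protecting group, but it accepts a more hindered enamine condensation.

Key step: step 7

## Route

Step 1
Reactants: 1 3-methyl-2-nitroanisole
Product: 2 1-bromo-4-methoxy-2-methyl-3-nitrobenzene
Conditions: NBS, MeCN, 60 °C
Reagents that add atoms: N-bromosuccinimide O=C1CCC(=O)N1Br
Why: Electrophilic aromatic bromination; the methoxy group directs para, that carbon is also ortho to the methyl group and meta to the nitro group, so it is the most activated open position.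

Step 2
Reactants: 2 1-bromo-4-methoxy-2-methyl-3-nitrobenzene
Product: 4 4-methoxy-2-methyl-3-nitroaniline, via diphenylmethylene imine 3 (not isolated)
Conditions: Ph2C=NH, Pd2(dba)3, rac-BINAP, Cs2CO3, PhMe, 100 °C; then 2 M HCl, THF, rt
Reagents that add atoms: benzophenone imine N=C(c1ccccc1)c1ccccc1
Why: Buchwald–Hartwig amination with an ammonia surrogate; the carbonate base spares the nitro group and the acidic benzylic methyl, and mild acid hydrolysis of imine 3 frees the primary aniline.

Step 3
Reactants: 4 4-methoxy-2-methyl-3-nitroaniline
Product: 5 6-bromo-4-methoxy-2-methyl-3-nitroaniline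
Conditions: NBS (1.0 equiv), DMF, 0 °C
Reagents that add atoms: N-bromosuccinimide O=C1CCC(=O)N1Br
Why: Electrophilic bromination directed by the free amino group; its para position and one ortho position are occupied, so only C6 is left, and one equivalent at low temperature limits attack ortho to methoxy.

Step 4
Reactants: 6 5-bromo-2-iodobenzaldehyde
Product: 8 2-(5-bromo-2-iodophenyl)acetaldehyde, via enol ether 7 (not isolated)
Conditions: Ph3P(CH2OMe)Cl, KOtBu, THF, 0 °C to rt; then 2 M HCl, THF, 50 °C
Reagents that add atoms: (methoxymethyl)triphenylphosphonium chloride [Cl-].COC[P+](c1ccccc1)(c1ccccc1)c1ccccc1; water O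
Why: Wittig methoxymethylenation followed by acid hydrolysis of the enol ether is the standard one-carbon homologation of an aryl aldehyde; neither the ylide nor dilute acid affects the aryl iodide or bromide, and the aldehyde is used at once.

Step 5
Reactants: 5 6-bromo-4-methoxy-2-methyl-3-nitroaniline; 8 2-(5-bromo-2-iodophenyl)acetaldehyde
Product: 10 5-bromo-1-(6-bromo-4-methoxy-2-methyl-3-nitrophenyl)-1H-indole, via aldimine 9 (not isolated)
Conditions: TsOH (cat.), 4 Å MS, PhMe, 60 °C; then CuI (10 mol%), N,N'-dimethylethylenediamine, K3PO4, DMF, 90 °C
Reagents that add atoms: none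
Why: Condensation gives aldimine 9, whose Z-enamine tautomer undergoes intramolecular Ullmann-type N-arylation; monovalent copper reacts with the aryl iodide much faster than with the two aryl bromides, and the five-membered closure is intramolecular.

Step 6
Reactants: 10 5-bromo-1-(6-bromo-4-methoxy-2-methyl-3-nitrophenyl)-1H-indole
Product: 11 5-bromo-1-{6-bromo-4-methoxy-3-nitro-2-[(E)-2-(pyrrolidin-1-yl)vinyl]phenyl}-1H-indole
Conditions: Me2NCH(OMe)2, pyrrolidine, DMF, 110 °C; concentrated and used crude
Reagents that add atoms: N,N-dimethylformamide dimethyl acetal COC(OC)N(C)C; pyrrolidine C1CCNC1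
Why: Enamine-forming half of the Leimgruber–Batcho synthesis; pyrrolidine exchanges into the formamide acetal to give a more reactive reagent, the nitro-acidified methyl condenses with loss of methanol, and the conjugated push-pull enamine forms as the E isomer under thermodynamic control.

Step 7
Reactants: 11 5-bromo-1-{6-bromo-4-methoxy-3-nitro-2-[(E)-2-(pyrrolidin-1-yl)vinyl]phenyl}-1H-indole
Product: 13 5-bromo-4-(5-bromoindol-1-yl)-7-methoxy-1H-indole, via aminoenamine 12 (not isolated)
Conditions: Fe powder, AcOH, silica gel, PhMe, 90 °C
Reagents that add atoms: none
Why: This is the reductive cyclization of the Leimgruber–Batcho indole synthesis. Zerovalent iron in acetic acid reduces the nitro group of 11 through the nitroso and hydroxylamine stages to the aniline, giving aminoenamine 12. Acetic acid protonates the enamine of 12 at its benzylic carbon (the future C3) to an iminium ion, and the new aniline nitrogen adds to the iminium carbon (the future C2), forming N1–C2 in a 5-exo-trig closure. Loss of pyrrolidine from the resulting aminal aromatizes the pyrrole ring and gives 13 with free N1–H. No stereocentre is formed. The step needs chemoselectivity for the nitro group over the two aryl C–Br bonds and the C2'–C3' double bond of indole B. This is secured by electron-transfer reduction with iron in place of catalytic hydrogenation, which would cleave C–Br. Silica gel and toluene dilute the acid and should limit hydrolysis of the enamine before the nitro group is reduced.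

Step 8
Reactants: 13 5-bromo-4-(5-bromoindol-1-yl)-7-methoxy-1H-indole
Product: 14 rivularin B, 3,5-dibromo-4-(3,5-dibromoindol-1-yl)-7-methoxy-1H-indole
Conditions: NBS (2.05 equiv), DMF, −20 to 0 °C, dark
Reagents that add atoms: N-bromosuccinimide O=C1CCC(=O)N1Br
Why: Electrophilic bromination of indoles at the β-position; C3 and C3' are far more nucleophilic than any remaining benzenoid carbon, so two equivalents at low temperature should stop at the tetrabromide.

## Compound list

1 | 3-methyl-2-nitroanisole | COc1cccc(C)c1[N+](=O)[O-] | starting material
2 | 1-bromo-4-methoxy-2-methyl-3-nitrobenzene | COc1ccc(Br)c(C)c1[N+](=O)[O-] | intermediate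
3 | N-(4-methoxy-2-methyl-3-nitrophenyl)-1,1-diphenylmethanimine | COc1ccc(N=C(c2ccccc2)c2ccccc2)c(C)c1[N+](=O)[O-] | intermediate
4 | 4-methoxy-2-methyl-3-nitroaniline | COc1ccc(N)c(C)c1[N+](=O)[O-] | intermediate
5 | 6-bromo-4-methoxy-2-methyl-3-nitroaniline | COc1cc(Br)c(N)c(C)c1[N+](=O)[O-] | intermediate
6 | 5-bromo-2-iodobenzaldehyde | O=Cc1cc(Br)ccc1I | starting material
7 | 4-bromo-1-iodo-2-(2-methoxyvinyl)benzene, mixture of E and Z isomers | COC=Cc1cc(Br)ccc1I | intermediate
8 | 2-(5-bromo-2-iodophenyl)acetaldehyde | O=CCc1cc(Br)ccc1I | intermediate
9 | (E)-N-(6-bromo-4-methoxy-2-methyl-3-nitrophenyl)-2-(5-bromo-2-iodophenyl)ethan-1-imine | COc1cc(Br)c(/N=C/Cc2cc(Br)ccc2I)c(C)c1[N+](=O)[O-] | intermediate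
10 | 5-bromo-1-(6-bromo-4-methoxy-2-methyl-3-nitrophenyl)-1H-indole | COc1cc(Br)c(-n2ccc3cc(Br)ccc32)c(C)c1[N+](=O)[O-] | intermediate
11 | 5-bromo-1-{6-bromo-4-methoxy-3-nitro-2-[(E)-2-(pyrrolidin-1-yl)vinyl]phenyl}-1H-indole | COc1cc(Br)c(-n2ccc3cc(Br)ccc32)c(/C=C/N2CCCC2)c1[N+](=O)[O-] | intermediate
12 | 4-bromo-3-(5-bromoindol-1-yl)-6-methoxy-2-[(E)-2-(pyrrolidin-1-yl)vinyl]aniline | COc1cc(Br)c(-n2ccc3cc(Br)ccc32)c(/C=C/N2CCCC2)c1N | intermediate
13 | 5-bromo-4-(5-bromoindol-1-yl)-7-methoxy-1H-indole | COc1cc(Br)c(-n2ccc3cc(Br)ccc32)c2cc[nH]c12 | intermediate
14 | rivularin B, 3,5-dibromo-4-(3,5-dibromoindol-1-yl)-7-methoxy-1H-indole | COc1cc(Br)c(-n2cc(Br)c3cc(Br)ccc32)c2c(Br)c[nH]c12 | target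

## Step count and risks

Total step count: 8. Longest linear sequence: 7 steps (steps 1, 2, 3, 5, 6, 7, 8) from 1; step 4 is the side branch from 6.

**Step 7 (key step).** The likely failure is incomplete reduction, with ring closure at the hydroxylamine stage leading to N-hydroxylated product. Hydrolysis and oligomerization of the enamine in hot acid before the nitro group is reduced is the second risk. Both arise because reduction and cyclization compete in one pot.

The fallback separates them. It sets out from 11: acidic methanol (TMSCl, MeOH, reflux) exchanges the enamine for the acetal 5-bromo-1-[6-bromo-2-(2,2-dimethoxyethyl)-4-methoxy-3-nitrophenyl]-1H-indole F1. Neutral reduction (Fe, NH4Cl, EtOH/H2O, 70 °C) gives 4-bromo-3-(5-bromoindol-1-yl)-2-(2,2-dimethoxyethyl)-6-methoxyaniline F2. Catalytic TsOH in toluene then closes N1–C2 with loss of methanol, and the sequence returns to the route at 13.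

**Step 6.** Deprotonation of the methyl group may be slow. It sits between the nitro group and indole B, and the nitro group is twisted out of conjugation by the neighbouring methoxy. Long heating would then erode the material.

The fallback uses a stronger base and the smallest electrophile. From 10, paraformaldehyde and KOtBu in DMSO at rt give 2-[3-bromo-2-(5-bromoindol-1-yl)-5-methoxy-6-nitrophenyl]ethanol F5. Dess–Martin oxidation gives 2-[3-bromo-2-(5-bromoindol-1-yl)-5-methoxy-6-nitrophenyl]acetaldehyde F6. Condensation with pyrrolidine over 4 Å MS returns to the route at 11.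

**Step 5.** Self-condensation of the enolizable aldehyde 8 may outrun imine formation with the di-ortho-substituted, weakly nucleophilic aniline 5. Intermolecular C–N coupling at an aryl bromide may also intrude.

The fallback traps the iminium ion by hydride. From 5 and 8, reductive amination (NaBH(OAc)3, TFA, CH2Cl2) gives 6-bromo-N-[2-(5-bromo-2-iodophenyl)ethyl]-4-methoxy-2-methyl-3-nitroaniline F3. Intramolecular amination (CuI, CsOAc, DMSO, 60 °C) gives 5-bromo-1-(6-bromo-4-methoxy-2-methyl-3-nitrophenyl)indoline F4. Dehydrogenation with DDQ in toluene returns to the route at 10.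

**Step 8.** Bromination may run past the two β-positions (at C2 or C6 of indole A), or lag at the peri-hindered C3. The electron-rich N–H indole may also suffer oxidative degradation under two equivalents of oxidant.

The fallback stages the two brominations. From 10, one equivalent of NBS gives 3,5-dibromo-1-(6-bromo-4-methoxy-2-methyl-3-nitrophenyl)-1H-indole F7. The conditions of step 6 give 3,5-dibromo-1-{6-bromo-4-methoxy-3-nitro-2-[(E)-2-(pyrrolidin-1-yl)vinyl]phenyl}-1H-indole F8. The conditions of step 7 give 5-bromo-4-(3,5-dibromoindol-1-yl)-7-methoxy-1H-indole F9. A single equivalent of NBS at −40 °C then brominates C3 and the sequence arrives at 14.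

**Step 3.** Bromination may go ortho to the methoxy group, or twice, because the position ortho to the amine is para to the nitro group and so partly deactivated.

The fallback replaces innate selectivity by chelation control. From 4, acetylation (Ac2O, pyridine) gives N-(4-methoxy-2-methyl-3-nitrophenyl)acetamide F10. Anilide-directed ortho-bromination under divalent palladium catalysis (Pd(OAc)2, NBS, TsOH, PhMe) gives N-(6-bromo-4-methoxy-2-methyl-3-nitrophenyl)acetamide F11. Hydrolysis (6 M HCl, EtOH, reflux) returns to the route at 5.

## Further compounds

F1 | step 7 | 5-bromo-1-[6-bromo-2-(2,2-dimethoxyethyl)-4-methoxy-3-nitrophenyl]-1H-indole | COc1cc(Br)c(-n2ccc3cc(Br)ccc32)c(CC(OC)OC)c1[N+](=O)[O-]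
F2 | step 7 | 4-bromo-3-(5-bromoindol-1-yl)-2-(2,2-dimethoxyethyl)-6-methoxyaniline | COc1cc(Br)c(-n2ccc3cc(Br)ccc32)c(CC(OC)OC)c1N
F3 | step 5 | 6-bromo-N-[2-(5-bromo-2-iodophenyl)ethyl]-4-methoxy-2-methyl-3-nitroaniline | COc1cc(Br)c(NCCc2cc(Br)ccc2I)c(C)c1[N+](=O)[O-]
F4 | step 5 | 5-bromo-1-(6-bromo-4-methoxy-2-methyl-3-nitrophenyl)indoline | COc1cc(Br)c(N2CCc3cc(Br)ccc32)c(C)c1[N+](=O)[O-]
F5 | step 6 | 2-[3-bromo-2-(5-bromoindol-1-yl)-5-methoxy-6-nitrophenyl]ethanol | COc1cc(Br)c(-n2ccc3cc(Br)ccc32)c(CCO)c1[N+](=O)[O-]
F6 | step 6 | 2-[3-bromo-2-(5-bromoindol-1-yl)-5-methoxy-6-nitrophenyl]acetaldehyde | COc1cc(Br)c(-n2ccc3cc(Br)ccc32)c(CC=O)c1[N+](=O)[O-]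
F7 | step 8 | 3,5-dibromo-1-(6-bromo-4-methoxy-2-methyl-3-nitrophenyl)-1H-indole | COc1cc(Br)c(-n2cc(Br)c3cc(Br)ccc32)c(C)c1[N+](=O)[O-]
F8 | step 8 | 3,5-dibromo-1-{6-bromo-4-methoxy-3-nitro-2-[(E)-2-(pyrrolidin-1-yl)vinyl]phenyl}-1H-indole | COc1cc(Br)c(-n2cc(Br)c3cc(Br)ccc32)c(/C=C/N2CCCC2)c1[N+](=O)[O-]
F9 | step 8 | 5-bromo-4-(3,5-dibromoindol-1-yl)-7-methoxy-1H-indole | COc1cc(Br)c(-n2cc(Br)c3cc(Br)ccc32)c2cc[nH]c12
F10 | step 3 | N-(4-methoxy-2-methyl-3-nitrophenyl)acetamide | COc1ccc(NC(C)=O)c(C)c1[N+](=O)[O-]
F11 | step 3 | N-(6-bromo-4-methoxy-2-methyl-3-nitrophenyl)acetamide | COc1cc(Br)c(NC(C)=O)c(C)c1[N+](=O)[O-]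
A1 | alternative 1 | ethyl 5-bromo-1-(5-bromo-7-methoxy-1-tosylindol-4-yl)indole-2-carboxylate | CCOC(=O)c1cc2cc(Br)ccc2n1-c1c(Br)cc(OC)c2c1ccn2S(=O)(=O)c1ccc(C)cc1
A2 | alternative 1 | ethyl (E)-2-{2-(4-bromophenyl)-2-(5-bromo-7-methoxy-1-tosylindol-4-yl)hydrazinylidene}propanoate | CCOC(=O)/C(C)=N/N(c1ccc(Br)cc1)c1c(Br)cc(OC)c2c1ccn2S(=O)(=O)c1ccc(C)cc1
A3 | alternative 2 | methyl 5-bromo-4-(5-bromoindol-1-yl)-7-methoxy-1H-indole-2-carboxylate | COC(=O)c1cc2c(-n3ccc4cc(Br)ccc43)c(Br)cc(OC)c2[nH]1
A4 | alternative 2 | methyl (Z)-2-azido-3-[3-bromo-2-(5-bromoindol-1-yl)-5-methoxyphenyl]acrylate | COC(=O)/C(N=[N+]=[N-])=C/c1cc(OC)cc(Br)c1-n1ccc2cc(Br)ccc21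
A5 | alternative 3 | 5-bromo-4-(5-bromoindol-1-yl)-7-methoxy-1-tosylindole | Cc1ccc(cc1)S(=O)(=O)n1ccc2c(-n3ccc4cc(Br)ccc43)c(Br)cc(OC)c21
A6 | alternative 3 | 4-amino-5-bromo-7-methoxy-1-tosylindole | COc1cc(Br)c(N)c2ccn(S(=O)(=O)c3ccc(C)cc3)c12
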